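**Retrosynthetic overview**
1. Numbering: C1 = ring carbonyl carbon, C2 = carbon bearing CH2O, C3 = olefinic CH, C4 = allylic CH2, C5 = ring stereocentre, C6 = CH2 next to the carbonyl. Side chain: C7(=CH2)–C8H2–C9H=C10H–C11(CH3)(OH)–C12H2O.
2. Endgame: both isobutyrates go on last (two primary OH against one tertiary OH). The C2 hydroxymethyl group comes from a Morita–Baylis–Hillman reaction. C7–C8, the C7 methylene and the E C9=C10 bond come from one ruthenium-catalysed alkene–alkyne coupling of (R)-5-ethynylcyclohex-2-enone with (R)-2-methylpent-4-ene-1,2-diol, itself made from (S)-2-methylglycidol.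
3. Key disconnection: C4–C5 and C6–C1 are cut together. The forward step is a catalytic asymmetric [4+2] cycloaddition of a vinylketene silyl acetal (C4=C3–C2=C1(OMe)(OSi), from methyl crotonate) with methyl (E)-5-(trimethylsilyl)pent-2-en-4-ynoate (C5=C6). It delivers the ring, the C5 stereocentre, the C2=C3 bond and C1 at the ketone level at once.
4. Enabling feature: in the cyclohexenone ring the chain C4H2–C3H=C2–C1(=O) is a vinylketene retron. C6 is α to the C1 carbonyl, so an ester parked on C6 polarises C5=C6 for the cycloaddition. Afterwards that ester is a β-keto ester and leaves as CO2.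
5. Ring order: the single carbocycle is formed in the key step; no other ring is made.

Key step: step 3

Assumption: the catalyst antipode is chosen so that the diene adds to the Re face at C5 of the enynoate, which gives (R)-C5. The sense of induction is inferred by analogy with related enoates and would have to be confirmed; the other antipode is equally accessible.

Step 1
Reactants: 1 3-(trimethylsilyl)prop-2-ynal; 2 methyl (triphenylphosphoranylidene)acetate
Product: 3 methyl (E)-5-(trimethylsilyl)pent-2-en-4-ynoate
Conditions: CH2Cl2, 0 °C to rt; chromatography to remove the minor Z isomer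
Reagents that add atoms: none
Why: Wittig olefination with a stabilised ylide should give mainly the E-enoate, and the neutral conditions leave the alkynylsilane intact.

Step 2
Reactants: 4 methyl (E)-but-2-enoate (methyl crotonate)
Product: 5 1-(tert-butyldimethylsilyloxy)-1-methoxybuta-1,3-diene (E/Z mixture at C1=C2)
Conditions: LiN(iPr)2 (LDA), THF/DMPU, −78 °C; TBSCl, −78 °C to rt; non-aqueous work-up, distillation
Reagents that add atoms: tert-butyldimethylsilyl chloride, CC(C)(C)[Si](C)(C)Cl
Why: γ-deprotonation of the crotonate by the LDA–DMPU complex and O-silylation of the extended enolate (silyl dienolate formation) should give the vinylketene silyl acetal, whose C1=C2 geometry is irrelevant because C1 ends as a carbonyl carbon.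

Step 3
Reactants: 3 methyl (E)-5-(trimethylsilyl)pent-2-en-4-ynoate; 5 1-(tert-butyldimethylsilyloxy)-1-methoxybuta-1,3-diene
Product: 7 methyl (1S,6R)-2-oxo-6-[(trimethylsilyl)ethynyl]cyclohex-3-ene-1-carboxylate, via mixed ketal cycloadduct 6 (not isolated)
Conditions: BINOL-derived N-triflyl imidodiphosphorimidate (IDPi) Brønsted acid (3 mol %), 5 (1.5 equiv), toluene, −40 °C; then 1 M HCl, THF, 0 °C
Reagents that add atoms: none
Why: Proposed new method: the IDPi acid is silylated by 5 to a silylium/IDPi ion pair, this O-silylates the ester carbonyl of 3, and the cationic dienophile adds the s-cis form of 5 in a polar asynchronous [4+2] cycloaddition in which the γ-terminus C4 binds the β-carbon C5 and the acetal carbon C1 binds the α-carbon C6, the silylium ion then passing to the next molecule of 3 and the mixed ketal 6 being hydrolysed to ketone 7 in the work-up. The closest known reaction types are the silylium/IDPi-catalysed Diels–Alder reaction of α,β-unsaturated methyl esters with simple dienes, the Mukaiyama–Michael addition of silyl ketene acetals to the same esters under the same catalysis and the thermal Diels–Alder reaction of 1,1-dioxygenated butadienes, and only the use of a vinylketene silyl acetal as the 4π partner under this catalysis is new. The one ring is closed as a suprafacial 4π+2π event, and if the two bonds form in sequence the second closure is a 6-(enolexo)-exo-trig attack of the C6 silyl ketene acetal on the C1 dioxocarbenium ion. C5 is controlled by the confined chiral anion, which should leave only the Re face at C5 of the silylated enoate open, C6 follows from the E geometry of 3 (trans to the alkynyl group) but is epimerisable and is erased in step 4, and the ketal centre C1 is erased in the work-up, so that the endo/exo ratio and the E/Z ratio of 5 are of no consequence. The step needs ortho regiochemistry, secured by the two oxygen donors on C1 and the ester on C6, γ- over α-attack of 5, secured by the unsubstituted C4 terminus and the crowded ion pair, 1,4- over 1,6-attack on the enynoate, secured by the silyl cap on the alkyne terminus, and ring closure ahead of silyl transfer, favoured because cation and nucleophile are generated next to each other in the s-cis adduct.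

Step 4
Reactants: 7 methyl (1S,6R)-2-oxo-6-[(trimethylsilyl)ethynyl]cyclohex-3-ene-1-carboxylate
Product: 9 (R)-5-ethynylcyclohex-2-en-1-one, via beta-keto acid 8 (not isolated)
Conditions: LiOH (3 equiv), THF/MeOH/H2O, argon, 0 °C to rt; then 1 M HCl to pH 3, 40 °C
Reagents that add atoms: none
Why: Saponification of the β-keto ester, hydroxide-induced protiodesilylation of the alkynylsilane and, after acidification, decarboxylation of the β-keto acid through its cyclic transition state should remove both temporary groups in one flask, erase the C6 stereocentre and leave the non-acidic C5 centre untouched.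

Step 5
Reactants: 10 (S)-2-methylglycidol [(S)-(2-methyloxiran-2-yl)methanol]
Product: 11 (R)-2-methylpent-4-ene-1,2-diol
Conditions: CH2=CHMgBr (2.5 equiv), CuI (10 mol %), THF, −30 to 0 °C; aq. NH4Cl
Reagents that add atoms: vinylmagnesium bromide, C=C[Mg]Br
Why: Copper-catalysed Grignard opening of the 2,2-disubstituted epoxide occurs by SN2 attack at the unhindered CH2, so no bond at the quaternary stereocentre is touched and the configuration of 10 is carried over (the descriptor changes from S to R only through the priority rules).

Step 6
Reactants: 9 (R)-5-ethynylcyclohex-2-en-1-one; 11 (R)-2-methylpent-4-ene-1,2-diol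
Product: 12 (5R)-5-[(4E,6R)-6,7-dihydroxy-6-methylhepta-1,4-dien-2-yl]cyclohex-2-en-1-one
Conditions: [CpRu(MeCN)3]PF6 (10 mol %), 11 (1.3 equiv), acetone, rt
Reagents that add atoms: none
Why: Ruthenium-catalysed alkene–alkyne coupling (formal Alder-ene reaction) proceeds by oxidative cyclisation to a ruthenacyclopentene with C–C bond formation at the internal alkyne carbon, β-hydride elimination of the allylic C10–H and reductive elimination, which should give the branched 1,4-diene with the C7 methylene and the E C9=C10 bond while free hydroxyls, the cyclic enone and both stereocentres are left alone.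

Step 7
Reactants: 12 (5R)-5-[(4E,6R)-6,7-dihydroxy-6-methylhepta-1,4-dien-2-yl]cyclohex-2-en-1-one
Product: 13 (5R)-5-[(4E,6R)-6,7-dihydroxy-6-methylhepta-1,4-dien-2-yl]-2-(hydroxymethyl)cyclohex-2-en-1-one
Conditions: 37 % aq. HCHO (3 equiv), DMAP (0.3 equiv), THF, rt
Reagents that add atoms: formaldehyde, C=O
Why: Morita–Baylis–Hillman reaction, in which conjugate addition of DMAP to the enone, aldol capture of formaldehyde at C2 and loss of DMAP restore the C2=C3 bond, and no stereocentre is formed or touched.

Step 8
Reactants: 13 (5R)-5-[(4E,6R)-6,7-dihydroxy-6-methylhepta-1,4-dien-2-yl]-2-(hydroxymethyl)cyclohex-2-en-1-one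
Product: 14 target, [(4R)-4-{(4E,6R)-6-hydroxy-6-methyl-7-[(2-methylpropanoyl)oxy]hepta-1,4-dien-2-yl}-6-oxocyclohex-1-en-1-yl]methyl 2-methylpropanoate
Conditions: (iPrCO)2O (2.4 equiv), pyridine, CH2Cl2, 0 °C to rt
Reagents that add atoms: isobutyric anhydride, CC(C)C(=O)OC(=O)C(C)C
Why: Acylation with an anhydride discriminates by steric demand, so the two primary alcohols should be esterified and the tertiary allylic alcohol left free, and the weakly nucleophilic base avoids SN2′ displacement of the new allylic ester.

**Compound list**
1 | 3-(trimethylsilyl)prop-2-ynal | C[Si](C)(C)C#CC=O | starting material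
2 | methyl (triphenylphosphoranylidene)acetate | COC(=O)C=P(c1ccccc1)(c1ccccc1)c1ccccc1 | starting material
3 | methyl (E)-5-(trimethylsilyl)pent-2-en-4-ynoate | COC(=O)/C=C/C#C[Si](C)(C)C | intermediate
4 | methyl (E)-but-2-enoate | C/C=C/C(=O)OC | starting material
5 | 1-(tert-butyldimethylsilyloxy)-1-methoxybuta-1,3-diene (E/Z mixture) | C=CC=C(OC)O[Si](C)(C)C(C)(C)C | intermediate
6 | methyl (1S,6R)-2-(tert-butyldimethylsilyloxy)-2-methoxy-6-[(trimethylsilyl)ethynyl]cyclohex-3-ene-1-carboxylate (epimers at the ketal carbon) | COC(=O)[C@@H]1C(OC)(O[Si](C)(C)C(C)(C)C)C=CC[C@H]1C#C[Si](C)(C)C | intermediate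
7 | methyl (1S,6R)-2-oxo-6-[(trimethylsilyl)ethynyl]cyclohex-3-ene-1-carboxylate | COC(=O)[C@@H]1C(=O)C=CC[C@H]1C#C[Si](C)(C)C | intermediate
8 | (1S,6R)-6-ethynyl-2-oxocyclohex-3-ene-1-carboxylic acid | OC(=O)[C@@H]1C(=O)C=CC[C@H]1C#C | intermediate
9 | (R)-5-ethynylcyclohex-2-en-1-one | C#C[C@@H]1CC=CC(=O)C1 | intermediate
10 | (S)-2-methylglycidol | C[C@]1(CO)CO1 | starting material
11 | (R)-2-methylpent-4-ene-1,2-diol | C[C@](O)(CO)CC=C | intermediate
12 | (5R)-5-[(4E,6R)-6,7-dihydroxy-6-methylhepta-1,4-dien-2-yl]cyclohex-2-en-1-one | C=C(C/C=C/[C@@](C)(O)CO)[C@@H]1CC=CC(=O)C1 | intermediate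
13 | (5R)-5-[(4E,6R)-6,7-dihydroxy-6-methylhepta-1,4-dien-2-yl]-2-(hydroxymethyl)cyclohex-2-en-1-one | C=C(C/C=C/[C@@](C)(O)CO)[C@@H]1CC=C(CO)C(=O)C1 | intermediate
14 | CNP0536801.1 (ring C5 R, carbinol C11 R, C9=C10 E) | C=C(C/C=C/[C@@](C)(O)COC(=O)C(C)C)[C@@H]1CC=C(COC(=O)C(C)C)C(=O)C1 | target

**Step count**
Total steps: 8. Longest linear sequence: 6 (steps 1, 3, 4, 6, 7, 8).

**Steps most likely to fail**

Risk 1, step 3 (Proposed new method).
- What may go wrong: the reaction may stop after the first bond when the diene reacts through its s-trans form, giving silyl transfer and an open-chain vinylogous Michael adduct. Attack through the α-carbon of the dienolate may compete. Face discrimination for the slim alkynyl substituent may be poor.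
- Fallback: it sets out from 3 and brings C1 in at the alcohol level, using known chemistry. Crotonaldehyde is converted with TBSOTf and Et3N into (E)-1-(tert-butyldimethylsilyloxy)buta-1,3-diene F1. A cationic oxazaborolidinium-catalysed Diels–Alder reaction of F1 with 3 follows (o-tolyl oxazaborolidine from diphenylprolinol, activated by HNTf2, CH2Cl2, −78 to −40 °C). It should give methyl (1S,2R,6R)-2-(tert-butyldimethylsilyloxy)-6-[(trimethylsilyl)ethynyl]cyclohex-3-ene-1-carboxylate F2. HF·pyridine then frees methyl (1S,2R,6R)-2-hydroxy-6-[(trimethylsilyl)ethynyl]cyclohex-3-ene-1-carboxylate F3, and Dess–Martin oxidation comes back to the route at 7.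

Risk 2, step 6.
- What may go wrong: branched/linear regioselectivity may erode because the alkyne sits on a secondary ring carbon, and the 1,2-diol may sequester the cationic ruthenium centre.
- Fallback: it sets out from 9 and forms C7–C8 and C9=C10 in separate events. Markovnikov hydroiodination (NaI, TMSCl, H2O, MeCN) should give (R)-5-(1-iodoethenyl)cyclohex-2-en-1-one F4. Stille coupling with allyltributylstannane (Pd2(dba)3, AsPh3, NMP) should give (R)-5-(penta-1,4-dien-2-yl)cyclohex-2-en-1-one F5. Racemic 2-methyl-2-vinyloxirane is converted into (R)-2-methylbut-3-ene-1,2-diol F6 by palladium-catalysed dynamic kinetic asymmetric addition of hydrogencarbonate (Pd2(dba)3·CHCl3, diaminocyclohexane-derived bis(diphenylphosphinobenzamide) ligand, NaHCO3, BEt3) and hydrolysis of the carbonate. E-selective cross metathesis of F5 with F6 (second-generation Hoveyda–Grubbs catalyst, CH2Cl2, 40 °C) comes back to the route at 12.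

Risk 3, step 7.
- What may go wrong: turnover may be slow, the diol may bind formaldehyde as hemiacetals, and the enone may dimerise in Rauhut–Currier fashion.
- Fallback: it sets out from 12 and replaces nucleophilic catalysis by cross-coupling. α-Iodination (I2, K2CO3, DMAP cat., THF/H2O) should give (5R)-5-[(4E,6R)-6,7-dihydroxy-6-methylhepta-1,4-dien-2-yl]-2-iodocyclohex-2-en-1-one F7. Stille coupling with (tributylstannyl)methanol (Pd(PPh3)4, toluene, 80 °C) comes back to the route at 13.

**Further compounds**
F1 | step 3 | (E)-1-(tert-butyldimethylsilyloxy)buta-1,3-diene | C=C/C=C/O[Si](C)(C)C(C)(C)C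
F2 | step 3 | methyl (1S,2R,6R)-2-(tert-butyldimethylsilyloxy)-6-[(trimethylsilyl)ethynyl]cyclohex-3-ene-1-carboxylate | COC(=O)[C@@H]1[C@H](O[Si](C)(C)C(C)(C)C)C=CC[C@H]1C#C[Si](C)(C)C
F3 | step 3 | methyl (1S,2R,6R)-2-hydroxy-6-[(trimethylsilyl)ethynyl]cyclohex-3-ene-1-carboxylate | COC(=O)[C@@H]1[C@H](O)C=CC[C@H]1C#C[Si](C)(C)C
F4 | step 6 | (R)-5-(1-iodoethenyl)cyclohex-2-en-1-one | C=C(I)[C@@H]1CC=CC(=O)C1
F5 | step 6 | (R)-5-(penta-1,4-dien-2-yl)cyclohex-2-en-1-one | C=CCC(=C)[C@@H]1CC=CC(=O)C1
F6 | step 6 | (R)-2-methylbut-3-ene-1,2-diol | C[C@](O)(CO)C=C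
F7 | step 7 | (5R)-5-[(4E,6R)-6,7-dihydroxy-6-methylhepta-1,4-dien-2-yl]-2-iodocyclohex-2-en-1-one | C=C(C/C=C/[C@@](C)(O)CO)[C@@H]1CC=C(I)C(=O)C1
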